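**Retrosynthetic overview**
1. Feature used: ring C of the target (O1, C2, C3, C4, C4a, C8a) is a 2-aryl-3-hydroxy-4-pyranone, the pyromeconic acid skeleton. Ring A adds only four carbons, the 1,3-dioxygenated chain C5–C6–C7–C8, across the C4a–C8a edge. The 4-hydroxybenzyl group sits on C8, the end that meets the O1-bearing carbon C8a.
2. The last disconnection removes four O-benzyl groups. The key disconnection cuts C8–C8a and C4a–C5. It gives a 2-aryl-3-benzyloxy-5-bromo-4-pyranone (two-carbon partner, bromine holding the oxidation level) and a benzylated 1-methoxy-1,3-bis(trimethylsilyloxy)diene (four-carbon partner).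
3. The bromopyranone goes back to pyromeconic acid: C2 iodination, O-benzylation, C5 bromination, then Suzuki coupling at C2 with the ring B boronic acid. The diene goes back to methyl acetoacetate and 4-benzyloxybenzyl chloride by dianion γ-alkylation and two silylations.
4. Ring order: ring C, ring B and the benzyl arene are bought. Ring A is the only ring built and is closed in the penultimate step.

Key step: step 8

Assumption: the target has no stereocentre and no stereogenic double bond, so there is no enantiomer to select; the double-bond geometries written for 12–14 are the usual ones for this diene class and vanish when ring A becomes aromatic.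

**Route**

Step 1
Reactants: 1 pyromeconic acid (3-hydroxy-4H-pyran-4-one)
Product: 2 3-hydroxy-2-iodo-4H-pyran-4-one
Conditions: NIS (1.05 equiv), MeCN, 0 °C → rt, dark
Reagents that add atoms: N-iodosuccinimide, O=C1CCC(=O)N1I
Why: Electrophilic iodination of the enolic 3-hydroxy-4-pyranone should go to C2, the enol β-carbon next to the free OH, which is the site where pyromeconic and kojic acids are known to take halogen, Mannich and aldol electrophiles.

Step 2
Reactants: 2 3-hydroxy-2-iodo-4H-pyran-4-one
Product: 3 3-(benzyloxy)-2-iodo-4H-pyran-4-one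
Conditions: BnBr (1.1 equiv), K2CO3 (1.2 equiv), DMF, rt
Reagents that add atoms: benzyl bromide, BrCc1ccccc1
Why: Williamson O-alkylation of the acidic enolic OH with a mild carbonate base should leave the vinylogous acyl iodide untouched and installs a group that falls in the final hydrogenolysis.

Step 3
Reactants: 3 3-(benzyloxy)-2-iodo-4H-pyran-4-one
Product: 5 3-(benzyloxy)-5-bromo-2-iodo-4H-pyran-4-one, via trans-5,6-dibromide 4 (not isolated)
Conditions: Br2 (1.05 equiv), CH2Cl2, 0 °C, dark; Et3N (1.2 equiv), 0 °C → rt
Reagents that add atoms: bromine, BrBr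
Why: This is the classical bromine addition–dehydrobromination used for α-bromination of chromones and 4-pyranones: Br2 adds anti across the only disubstituted enol-ether bond C5=C6 to give 4, triethylamine removes the acidic H5 and expels the C6 bromide so that bromine can only remain on C5, and the step precedes the arrival of ring B because a dibenzyloxyphenyl ring would compete for bromine.

Step 4
Reactants: 5 3-(benzyloxy)-5-bromo-2-iodo-4H-pyran-4-one; 6 3,4-bis(benzyloxy)phenylboronic acid
Product: 7 3-(benzyloxy)-2-[3,4-bis(benzyloxy)phenyl]-5-bromo-4H-pyran-4-one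
Conditions: 6 (1.0 equiv), Pd(PPh3)4 (5 mol %), Na2CO3 (2 equiv), 1,4-dioxane/H2O, 60 °C
Reagents that add atoms: none
Why: The Suzuki–Miyaura coupling should be chemoselective because oxidative addition into C2–I (weaker bond, β-carbon of the vinylogous ester, next to O1) is much faster than into C5–Br when one equivalent of 6 is used at moderate temperature.

Step 5
Reactants: 8 methyl acetoacetate; 9 4-(benzyloxy)benzyl chloride
Product: 11 methyl 5-[4-(benzyloxy)phenyl]-3-oxopentanoate, via acetoacetate dianion 10 (not isolated)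
Conditions: NaH (1.1 equiv), THF, 0 °C; n-BuLi (1.05 equiv), 0 °C; 9, 0 °C → rt; dilute HCl
Reagents that add atoms: none
Why: In the γ-alkylation of the acetoacetate dianion the more basic terminal carbanion displaces the benzylic chloride, which gives the linear keto ester with the ArCH2 group on the future C8.

Step 6
Reactants: 11 methyl 5-[4-(benzyloxy)phenyl]-3-oxopentanoate
Product: 12 methyl (E)-5-[4-(benzyloxy)phenyl]-3-(trimethylsilyloxy)pent-2-enoate (E drawn; the Z isomer serves equally)
Conditions: TMSCl (1.5 equiv), Et3N (1.6 equiv), toluene, rt, 2–3 d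
Reagents that add atoms: chlorotrimethylsilane, C[Si](C)(C)Cl
Why: O-silylation of the enolised β-keto ester under amine base (soft enolisation) gives the 3-silyloxy enoate, the standard first stage in making 1,3-bis(silyloxy)dienes.

Step 7
Reactants: 12 methyl (E)-5-[4-(benzyloxy)phenyl]-3-(trimethylsilyloxy)pent-2-enoate
Product: 14 (1Z,3Z)-5-[4-(benzyloxy)phenyl]-1-methoxy-1,3-bis(trimethylsilyloxy)penta-1,3-diene, via lithium dienolate 13 (not isolated)
Conditions: LDA (1.2 equiv), THF, −78 °C; TMSCl (1.3 equiv), −78 °C → rt; pentane, filtration under Ar, used crude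
Reagents that add atoms: chlorotrimethylsilane, C[Si](C)(C)Cl
Why: Kinetic γ-deprotonation of the silyloxy enoate gives the extended ester dienolate 13, which TMSCl traps on oxygen (O-silylation of an ester enolate) to give the ketene-acetal diene, and 4-alkyl members of this class form with the 3Z geometry.

Step 8
Reactants: 7 3-(benzyloxy)-2-[3,4-bis(benzyloxy)phenyl]-5-bromo-4H-pyran-4-one; 14 (1Z,3Z)-5-[4-(benzyloxy)phenyl]-1-methoxy-1,3-bis(trimethylsilyloxy)penta-1,3-diene
Product: 19 3,3',4'-tri-O-benzyl-8-[4-(benzyloxy)benzyl]quercetin, via silyloxypyrylium triflate 15 (not isolated), via conjugate adduct 16 (not isolated), via bromo diketone 17 (not isolated), via 7-O-silyl ether 18 (not isolated)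
Conditions: 7, TMSOTf (2.2 equiv), 2,6-di-tert-butyl-4-methylpyridine (0.2 equiv), CH2Cl2, 0 °C → rt, 1 h; 14 (1.5 equiv), −78 °C → rt, 16 h, strictly anhydrous; DBU (5 equiv), 0 °C → rt; 1 M HCl, THF
Reagents that add atoms: none
Why: Proposed new method: O-silylation of the C4 carbonyl of 7 by TMSOTf gives the aromatic cation 15, and the most nucleophilic carbon of 14, the terminal CH that carries the benzyl group, bonds to position 6 of the cation in a vinylogous Mukaiyama–Michael addition that makes C8–C8a and leaves the 2H-pyran 16. The brominated enol silane carbon of 16 (future C4a), which is fed both by its own silyloxy group and by O1 through C2=C3, then attacks the side-chain ester carbon held O-silylated by the second equivalent of TMSOTf, a 6-(enolexo)-exo-trig Claisen-type closure that makes C4a–C5 and closes ring A, and if the first-formed cation collapses before it sheds its silyl group the same two bonds come from one asynchronous cationic [4+2] addition. Expulsion of MeOSiMe3 from the C5 ketal gives 17, DBU takes HBr from C8a–H and C4a–Br, and the resulting cyclohexenedione enolises to the resorcinol 18, so the bromine pays for the aromatisation and no oxidant is needed. The nearest known chemistry is the silyl-triflate-mediated addition of enol silanes and 1,3-bis(silyloxy)dienes to 4-silyloxy(benzo)pyrylium salts, which ends after the first bond, and the Diels–Alder/dehydrohalogenation of the same dienes with haloquinones, which makes both bonds; a monocyclic 4-pyranone has not been annulated in this way. The selectivity needed is the orientation of the diene, and the substrate fixes it: position 2 is blocked by ring B, position 4 carries the silyloxy group, the bromine marks the carbon that must become C4a, and because O1 is already bonded to the carbon that receives the benzylated terminus a 6-benzyl isomer cannot arise. The sp3 centres at C8, C8a and C4a in 16 and 17 form as mixtures and are all erased on aromatisation, so no stereocontrol is called for.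

Step 9
Reactants: 19 3,3',4'-tri-O-benzyl-8-[4-(benzyloxy)benzyl]quercetin
Product: 20 8-(4-hydroxybenzyl)quercetin (target)
Conditions: H2 (1 atm), 10 % Pd/C, THF/MeOH, rt; filtration and concentration under Ar
Reagents that add atoms: none
Why: Catalytic hydrogenolysis of benzyl ethers over palladium, routine on benzylated flavonols, should free all four hydroxyl groups and leave the C2=C3 bond, the C4 carbonyl and the diarylmethane C8–CH2 bond intact at one atmosphere.

**Compound list**
1 | pyromeconic acid (3-hydroxy-4H-pyran-4-one) | O=c1ccocc1O | starting material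
2 | 3-hydroxy-2-iodo-4H-pyran-4-one | O=c1ccoc(I)c1O | intermediate
3 | 3-(benzyloxy)-2-iodo-4H-pyran-4-one | O=c1ccoc(I)c1OCc1ccccc1 | intermediate
4 | (±)-trans-3-(benzyloxy)-5,6-dibromo-2-iodo-5,6-dihydro-4H-pyran-4-one (pyranone numbering; one enantiomer drawn; not isolated) | O=C1C(OCc2ccccc2)=C(I)O[C@@H](Br)[C@@H]1Br | intermediate
5 | 3-(benzyloxy)-5-bromo-2-iodo-4H-pyran-4-one | O=c1c(Br)coc(I)c1OCc1ccccc1 | intermediate
6 | 3,4-bis(benzyloxy)phenylboronic acid | OB(O)c1ccc(OCc2ccccc2)c(OCc2ccccc2)c1 | starting material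
7 | 3-(benzyloxy)-2-[3,4-bis(benzyloxy)phenyl]-5-bromo-4H-pyran-4-one | O=c1c(Br)coc(-c2ccc(OCc3ccccc3)c(OCc3ccccc3)c2)c1OCc1ccccc1 | intermediate
8 | methyl acetoacetate | CC(=O)CC(=O)OC | starting material
9 | 4-(benzyloxy)benzyl chloride | ClCc1ccc(OCc2ccccc2)cc1 | starting material
10 | sodium lithium dianion of methyl acetoacetate (not isolated) | [Na+].[Li+].C=C([O-])C=C([O-])OC | intermediate
11 | methyl 5-[4-(benzyloxy)phenyl]-3-oxopentanoate | COC(=O)CC(=O)CCc1ccc(OCc2ccccc2)cc1 | intermediate
12 | methyl (E)-5-[4-(benzyloxy)phenyl]-3-(trimethylsilyloxy)pent-2-enoate | COC(=O)/C=C(/O[Si](C)(C)C)CCc1ccc(OCc2ccccc2)cc1 | intermediate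
13 | lithium dienolate of 12 (not isolated) | [Li+].CO/C([O-])=C/C(O[Si](C)(C)C)=C/Cc1ccc(OCc2ccccc2)cc1 | intermediate
14 | (1Z,3Z)-5-[4-(benzyloxy)phenyl]-1-methoxy-1,3-bis(trimethylsilyloxy)penta-1,3-diene | CO/C(O[Si](C)(C)C)=C/C(O[Si](C)(C)C)=C/Cc1ccc(OCc2ccccc2)cc1 | intermediate
15 | 3-(benzyloxy)-2-[3,4-bis(benzyloxy)phenyl]-5-bromo-4-(trimethylsilyloxy)pyrylium triflate (not isolated) | C[Si](C)(C)Oc1c(Br)c[o+]c(-c2ccc(OCc3ccccc3)c(OCc3ccccc3)c2)c1OCc1ccccc1.[O-]S(=O)(=O)C(F)(F)F | intermediate
16 | methyl 4-{3-(benzyloxy)-2-[3,4-bis(benzyloxy)phenyl]-5-bromo-4-(trimethylsilyloxy)-6H-pyran-6-yl}-5-[4-(benzyloxy)phenyl]-3-(trimethylsilyloxy)pent-2-enoate (mixture of stereoisomers; not isolated) | COC(=O)C=C(O[Si](C)(C)C)C(Cc1ccc(OCc2ccccc2)cc1)C1OC(-c2ccc(OCc3ccccc3)c(OCc3ccccc3)c2)=C(OCc2ccccc2)C(O[Si](C)(C)C)=C1Br | intermediate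
17 | 3-(benzyloxy)-8-[4-(benzyloxy)benzyl]-2-[3,4-bis(benzyloxy)phenyl]-4a-bromo-7-(trimethylsilyloxy)-8,8a-dihydro-4H-chromene-4,5(4aH)-dione (mixture of diastereomers; not isolated) | O=C1C=C(O[Si](C)(C)C)C(Cc2ccc(OCc3ccccc3)cc2)C2OC(-c3ccc(OCc4ccccc4)c(OCc4ccccc4)c3)=C(OCc3ccccc3)C(=O)C12Br | intermediate
18 | 3,3',4'-tri-O-benzyl-8-[4-(benzyloxy)benzyl]-7-O-(trimethylsilyl)quercetin (not isolated) | O=c1c(OCc2ccccc2)c(-c2ccc(OCc3ccccc3)c(OCc3ccccc3)c2)oc2c(Cc3ccc(OCc4ccccc4)cc3)c(O[Si](C)(C)C)cc(O)c12 | intermediate
19 | 3,3',4'-tri-O-benzyl-8-[4-(benzyloxy)benzyl]quercetin | O=c1c(OCc2ccccc2)c(-c2ccc(OCc3ccccc3)c(OCc3ccccc3)c2)oc2c(Cc3ccc(OCc4ccccc4)cc3)c(O)cc(O)c12 | intermediate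
20 | 8-(4-hydroxybenzyl)quercetin | O=c1c(O)c(-c2ccc(O)c(O)c2)oc2c(Cc3ccc(O)cc3)c(O)cc(O)c12 | target

**Step count**
Total: 9 steps. Longest linear sequence: 6 steps (1, 2, 3, 4, 8, 9). The diene branch (5, 6, 7) joins at step 8.

**Steps most likely to fail**

1. Step 8 (new method).
- The sequence may halt after the first bond, because an O-silylated β-silyloxy acrylate is a weak acylating agent and a brominated enol silane is only a modest nucleophile.
- If DBU or water meets unclosed 16, the freed β-keto ester chain can divert in two ways. One is retro-oxa-Michael opening of ring C followed by aldol closure on C4. The other is enolate O-attack at the bromine-bearing carbon (Feist–Benary mode).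
- The 2H-pyran can also open electrocyclically.
- In 17, H8a is not acidified by any carbonyl, so ionisation of the C8a–O1 bond with loss of positive bromine can compete with loss of HBr.
- Fallback (known chemistry: ring A is bought and the C8–CH2 bond is made by cross-coupling). It sets out from 9 and rejoins the route at 20. Bought quercetin F1 is perbenzylated (BnBr, K2CO3, DMF, 80 °C) to 3,5,7,3',4'-penta-O-benzylquercetin F2. NIS with catalytic TFA in MeCN/CH2Cl2 iodinates ring A at C8, the position favoured by fully O-alkylated 5,7-dioxygenated flavones, to give 8-iodo-penta-O-benzylquercetin F3. Chloride 9 is inserted with zinc dust/LiCl in THF to give 4-(benzyloxy)benzylzinc chloride F4. Negishi coupling of F3 with F4 (Pd(OAc)2/SPhos, THF, rt to 50 °C) gives penta-O-benzyl-8-[4-(benzyloxy)benzyl]quercetin F5. Hydrogenolysis of F5 under the conditions of step 9 gives 20.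

2. Step 3.
- Bromine may attack C2 in the ipso sense, exchanging iodine for bromine.
- Triethylamine may add to the activated C2 or C6 position of the dihalide.
- Fallback (C–H metalation in place of electrophilic bromination, with ring B installed first). It sets out from 3 and rejoins at 7. Suzuki–Miyaura coupling of 3 with 6 under the conditions of step 4 gives 3-(benzyloxy)-2-[3,4-bis(benzyloxy)phenyl]-4H-pyran-4-one F6. Carbonyl-directed zincation with TMPZnCl·LiCl in THF, the α-selective mode known for chromones, gives the pyranon-5-ylzinc chloride F7. Quenching with 1,2-dibromotetrachloroethane puts bromine on C5 only and leaves the electron-rich ring B untouched, giving 7.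

3. Step 4.
- Aqueous carbonate may add at C2 or C6 and open the dihalopyranone ring.
- A second oxidative addition at C5–Br may lead to double arylation.
- Fallback (base-free and water-free Negishi coupling at room temperature). It sets out from 5 and rejoins at 7. Bought 4-bromo-1,2-bis(benzyloxy)benzene F8 undergoes bromine–lithium exchange (n-BuLi, THF, −78 °C) to 3,4-bis(benzyloxy)phenyllithium F9. ZnCl2 converts F9 into 3,4-bis(benzyloxy)phenylzinc chloride F10. F10 (1.0 equiv) couples with 5 at the C–I bond (Pd(PPh3)4, THF, rt) to give 7.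

**Further compounds**
F1 | step 8 | quercetin (bought) | O=c1c(O)c(-c2ccc(O)c(O)c2)oc2cc(O)cc(O)c12
F2 | step 8 | 3,5,7,3',4'-penta-O-benzylquercetin | O=c1c(OCc2ccccc2)c(-c2ccc(OCc3ccccc3)c(OCc3ccccc3)c2)oc2cc(OCc3ccccc3)cc(OCc3ccccc3)c12
F3 | step 8 | 8-iodo-penta-O-benzylquercetin | O=c1c(OCc2ccccc2)c(-c2ccc(OCc3ccccc3)c(OCc3ccccc3)c2)oc2c(I)c(OCc3ccccc3)cc(OCc3ccccc3)c12
F4 | step 8 | 4-(benzyloxy)benzylzinc chloride | Cl[Zn]Cc1ccc(OCc2ccccc2)cc1
F5 | step 8 | penta-O-benzyl-8-[4-(benzyloxy)benzyl]quercetin | O=c1c(OCc2ccccc2)c(-c2ccc(OCc3ccccc3)c(OCc3ccccc3)c2)oc2c(Cc3ccc(OCc4ccccc4)cc3)c(OCc3ccccc3)cc(OCc3ccccc3)c12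
F6 | step 3 | 3-(benzyloxy)-2-[3,4-bis(benzyloxy)phenyl]-4H-pyran-4-one | O=c1ccoc(-c2ccc(OCc3ccccc3)c(OCc3ccccc3)c2)c1OCc1ccccc1
F7 | step 3 | {3-(benzyloxy)-2-[3,4-bis(benzyloxy)phenyl]-4-oxo-4H-pyran-5-yl}zinc chloride | O=c1c([Zn]Cl)coc(-c2ccc(OCc3ccccc3)c(OCc3ccccc3)c2)c1OCc1ccccc1
F8 | step 4 | 4-bromo-1,2-bis(benzyloxy)benzene (bought) | Brc1ccc(OCc2ccccc2)c(OCc2ccccc2)c1
F9 | step 4 | 3,4-bis(benzyloxy)phenyllithium | [Li]c1ccc(OCc2ccccc2)c(OCc2ccccc2)c1
F10 | step 4 | 3,4-bis(benzyloxy)phenylzinc chloride | Cl[Zn]c1ccc(OCc2ccccc2)c(OCc2ccccc2)c1
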